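# Total synthesis proposal for taiwanhomoflavone A (21)

## Analysis of the target

1. Taiwanhomoflavone A (21, C33H24O10) is a biflavone of the amentoflavone type. Two 2-arylchromen-4-ones are joined by one C–C bond between C3' of the anisole ring B of unit 1 (rings A, C, B) and C8'' of the trioxygenated carbocycle D of unit 2 (rings D, E, F).
2. Unit 1 carries 5-OH, 6-CH3 and 7-OCH3 on ring A, whose only C–H is C8, and 4'-OCH3 on ring B. Unit 2 has free hydroxyl groups at C5'', C7'' and C4'''.
3. There is no stereocentre. The only stereogenic element is the C3'–C8'' axis with three ortho substituents (4'-OCH3, 7''-OH, O1''), and the SMILES gives no descriptor for it.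
4. The first difficulty is this hindered biaryl bond, which must end at C8'' and not at C6'', a position of almost the same electronic character.
5. The second is the same 6/8 ambiguity in ring A. A 2,6-dihydroxyacetophenone precursor can close ring C in two directions, and strong acid can interconvert the isomers by Wessely–Moser ring opening.
6. The third is oxygen differentiation: of the six aryl oxygens outside the pyranone rings, two end as methyl ethers and four as free phenols, two of them chelated peri-hydroxyls.
7. The sensitive groups are the two γ-pyranone rings, which open when hydroxide or carbon nucleophiles attack C2 or C2'', and ring D, which is easily oxidised, halogenated or C-alkylated.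
8. The plan exploits one feature of ring D (C4a''–C5''–C6''–C7''–C8''–C8a''). It is a masked cyclohexane-1,3,5-trione in which C5''–C6''–C7'' is a malonyl unit and C8''–C8a''(O1'')=C4a'' is an enol ether with its α' and α carbons. Ring D can therefore be built around a C8'' that already carries ring B as a benzyl substituent.

## Retrosynthetic reasoning

**21 ⇒ 20.** Only two O–C bonds are cut: O–CH3 at C5 and O–CH2Ph at C4'''. One Lewis acid should remove both groups. The C5 ether is activated by chelation to C4=O, and the benzyl ether by its stabilised cation. The methyl ethers at C7 and C4' belong to the target and must stay, so the forward reaction has to distinguish three methyl ethers by position alone.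

**20 ⇒ 16 + 17 (key disconnection).**
- Two C–C bonds of ring D are cut, C7''–C8'' and C4a''–C5''.
- Ring D disappears. Its C5''–C6''–C7'' segment is malonyl dichloride 17.
- What remains is a monocyclic γ-pyranone (ring E) whose C8a'' bears C8'' as a benzylic carbon, activated as the silyl trienol ether 16.
- The cut is made here and not at C3'–C8'' because it turns the tri-ortho-substituted biaryl bond into the ordinary benzyl–aryl bond already present in starting material 5.
- No aryl–aryl coupling, no halogenation or metalation of a flavone and no protection of ring D is then needed.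
- The C6''/C8'' question also vanishes. O1''–C8a'' and C8''–C3' exist before ring D does, so the aryl group can only end up next to the ring oxygen.
- The precursor lacks one ring, the axis and both hydroxyl groups of ring D.
- The forward reaction has to acylate C8'' and C4a'' with the two ends of one reagent and then aromatise.

**16 ⇒ 15.** Only the O–Si bond at C4'' is cut, with return of one proton to C8''. This makes the nucleophile without a strong base, which the flavone of unit 1 would not tolerate well.

**15 ⇒ 10 + 12.** Ring E is cut at O1''–C2'' and C3''–C4''. These are the two bonds formed when the acylketene 13, released from 10, adds as a heterodiene to the enol ether 12. The adduct 14 aromatises by loss of its alkoxy group. This cut is preferred to an open 1,3,5-triketone because it is thermal and neutral. It also places the benzyl group on C8a'' and ring F on C2'' without ambiguity.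

**10 ⇒ 8 + 9, and 12 ⇒ 11.** The C8a''–C4a'' bond is cut to the arylacetic acid 8 and Meldrum's acid 9, which supplies C4a'' and C4''. The enol ether 12 is cut at the aryl–vinyl bond to the aryl iodide 11.

**8 ⇒ 7 ⇒ 4 + 6.** Ring C is cut at O1–C2 (oxidative cyclisation of the chalcone 7) and at C2–C3 (aldol condensation of the acetophenone 4 with the aldehyde 6). This conventional construction is kept on purpose, so that the risk of the route stays in the key step. A C-methylated analogue of 17 could in principle build ring A in the same way as ring D, but that would double the risk.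

**4 ⇒ 3 ⇒ 1, and 6 ⇒ 5.**
- The acetyl–aryl bond of 4 is cut to the phenol 3. In 3 the para position is blocked by the methyl group and the two ortho positions are equivalent.
- Only one acetophenone can therefore form, and it has a single free hydroxyl group. This fixes the methyl group at C6 of the flavone and not at C8.
- 3 comes from 1 by functionalisation of its only unhindered C–H bond.
- 6 comes from 5 by introduction of one carbon para to the methoxy group.

## Alternatives that were turned down

**Alternative 1:** the textbook cut of C3'–C8'' between two finished flavones.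
- *Forward key step:* Suzuki–Miyaura coupling of the 3'-boronate A1 with the 8-iodoflavone A2 under a zerovalent palladium catalyst.
- *Reason for rejection:* the step forms one bond between two partners that are each half as complex as the target, so it simplifies little.
  - Both flavones must be built separately, each with its own protecting groups.
  - Iodination to A2 has to choose C8'' over C6''.
  - The coupling joins an electron-rich, doubly ortho-substituted iodide to an ortho-alkoxy boronate that is prone to protodeboronation.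
  - By count of operations it is no shorter than the chosen route.
  - It is kept only as the fallback for the key step.

**Alternative 2:** the same bond cut in the biosynthetic sense, between two unfunctionalised monomers.
- *Forward key step:* one-electron oxidation of a mixture of the 4'-phenol A3 and apigenin A4 to the cross-coupled biflavone A5, followed by O-methylation at C4'.
- *Reason for rejection:* it is very short, but the substrates offer no element of control.
  - A4 has its own 4'''-phenol, which is as oxidisable as that of A3.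
  - Spin density sits on O4', C3', C5', C6'' and C8''. Homo- and cross-coupling through C–C and C–O bonds all compete.
  - Both phenols are conjugated to electron-poor pyranones, so they are hard to oxidise, while A5 should be oxidised more easily than either monomer.
  - The final methylation of 4'-OH in A5 would have to ignore 7''-OH and 4'''-OH of similar acidity.

**Alternative 3:** ring D built first from an open chain, cut at C7''–C8''.
- *Forward key step:* Dieckmann-type folding of the triketo ester A6 to the 2-arylbenzene-1,3,5-triol A7. A thermal Mentzer-type annulation of ring E with an aroylacetic ester would follow.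
- *Reason for rejection:* A7 is locally C2-symmetric.
  - After C-acylation two different hydroxyl groups flank the new acyl group. The one remote from ring B is less hindered, so closure should favour the 3'–6'' isomer A8.
  - A Wessely–Moser equilibration cannot be counted on to correct this.
  - Differentiating the hydroxyl groups would cost protecting-group steps, and A6 itself requires dianion chemistry on a flavone.
  - The chosen route keeps the idea of growing ring D around C8'' but sets O1''–C8a'' first.

Key step: step 10

Assumption: the SMILES defines no configuration for the C3'–C8'' axis, so 21 is taken as the configurationally undefined (racemic) biaryl and no control of the axis is planned.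

## Route

Step 1
Reactants: 1 2,6-dimethoxytoluene
Product: 3 3,5-dimethoxy-4-methylphenol, via aryl pinacol boronate 2 (not isolated)
Conditions: [Ir(OMe)(cod)]2 (1.5 mol %), 4,4'-di-tert-butyl-2,2'-bipyridine (3 mol %), B2pin2 (1.0 equiv), THF, 80 °C; then 30% aq. H2O2, NaOH, THF, 0 °C to rt
Reagents that add atoms: bis(pinacolato)diboron CC1(C)OB(OC1(C)C)B1OC(C)(C)C(C)(C)O1; hydrogen peroxide OO
Why: Iridium-catalysed C–H borylation is governed by sterics, and C4 of 1 is the only C–H bond without an ortho substituent. Oxidation of the C–B bond of 2 at the same carbon should give the symmetric phenol 3 (one-pot borylation–oxidation).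

Step 2
Reactants: 3 3,5-dimethoxy-4-methylphenol
Product: 4 1-(6-hydroxy-2,4-dimethoxy-3-methylphenyl)ethan-1-one
Conditions: Ac2O (2 equiv), BF3·OEt2 (3 equiv), 80 °C; then H2O, 60 °C
Reagents that add atoms: acetic anhydride CC(=O)OC(C)=O
Why: Friedel–Crafts acylation (or O-acetylation and Fries rearrangement) of an electron-rich phenol. The para position is blocked by the methyl group and the two ortho positions are equivalent, so only one acetophenone can form. The chelated ketone deactivates the ring against a second acylation.

Step 3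
Reactants: 5 methyl 2-(2-methoxyphenyl)acetate
Product: 6 methyl 2-(5-formyl-2-methoxyphenyl)acetate
Conditions: Cl2CHOMe (1.5 equiv), TiCl4 (2.2 equiv), CH2Cl2, 0 °C; then ice, 1 M HCl
Reagents that add atoms: dichloromethyl methyl ether COC(Cl)Cl; water O
Why: Rieche formylation; the methoxy group directs the electrophile para to itself (C5), the ortho position being more crowded. The ester is used because the reagent would turn a free acid into its chloride.

Step 4
Reactants: 4 1-(6-hydroxy-2,4-dimethoxy-3-methylphenyl)ethan-1-one; 6 methyl 2-(5-formyl-2-methoxyphenyl)acetate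
Product: 7 2-{5-[(1E)-3-(6-hydroxy-2,4-dimethoxy-3-methylphenyl)-3-oxoprop-1-en-1-yl]-2-methoxyphenyl}acetic acid
Conditions: KOH (50% aq., excess), EtOH, rt; then 1 M HCl to pH 2
Reagents that add atoms: potassium hydroxide [K+].[OH-]
Why: Claisen–Schmidt condensation; E1cB loss of water should give the E-enone. The methyl ester is saponified in the same pot, which is wanted: the acid is needed in step 6, and the carboxylate keeps the benzylic CH2 from enolising.

Step 5
Reactants: 7 chalcone acid
Product: 8 2-[5-(5,7-dimethoxy-6-methyl-4-oxo-4H-chromen-2-yl)-2-methoxyphenyl]acetic acid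
Conditions: I2 (10 mol %), DMSO, 130 °C; aq. Na2S2O3 work-up
Reagents that add atoms: none
Why: Iodine-catalysed oxidative cyclisation of a 2'-hydroxychalcone (oxa-Michael addition, α-iodination, loss of HI, reoxidation of HI by DMSO). 7 has one free phenol only, so ring C can close only in the direction that puts the methyl group at C6.

Step 6
Reactants: 8 flavone acid; 9 Meldrum's acid (2,2-dimethyl-1,3-dioxane-4,6-dione)
Product: 10 5-{2-[5-(5,7-dimethoxy-6-methyl-4-oxo-4H-chromen-2-yl)-2-methoxyphenyl]-1-hydroxyethylidene}-2,2-dimethyl-1,3-dioxane-4,6-dione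
Conditions: DCC (1.1 equiv), DMAP (1.5 equiv), CH2Cl2, 0 °C to rt; aq. KHSO4 wash
Reagents that add atoms: none
Why: Carbodiimide-mediated C-acylation of Meldrum's acid, a standard reaction of arylacetic acids. The conditions are mild enough for the flavone.

Step 7
Reactants: 11 1-(benzyloxy)-4-iodobenzene
Product: 12 1-(benzyloxy)-4-(1-ethoxyethenyl)benzene
Conditions: tributyl(1-ethoxyvinyl)stannane (1.1 equiv), Pd(PPh3)4 (5 mol %), toluene, 100 °C; filtration through basic alumina
Reagents that add atoms: tributyl(1-ethoxyvinyl)stannane CCCC[Sn](CCCC)(CCCC)C(=C)OCC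
Why: Stille coupling of an aryl iodide with an α-alkoxyvinylstannane. A non-acidic work-up keeps the enol ether intact.

Step 8
Reactants: 10 acyl Meldrum's acid; 12 1-(benzyloxy)-4-(1-ethoxyethenyl)benzene
Product: 15 2-(3-{[6-(4-(benzyloxy)phenyl)-4-oxo-4H-pyran-2-yl]methyl}-4-methoxyphenyl)-5,7-dimethoxy-6-methyl-4H-chromen-4-one, via acylketene 13 (not isolated), via ethoxy dihydropyranone 14 (not isolated)
Conditions: 12 (2.5 equiv), 4 Å molecular sieves, toluene, 100 °C; then TsOH·H2O (10 mol %), THF, rt
Reagents that add atoms: none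
Why: Thermolysis of an acyl Meldrum's acid releases the acylketene 13, which adds to the electron-rich enol ether in a hetero-Diels–Alder reaction: the ketene carbon bonds to the CH2 terminus and the acyl oxygen to the oxygenated carbon. Acid-catalysed loss of the alkoxy group from 14 gives the γ-pyranone, a known pyranone synthesis from acyl Meldrum's acids and vinyl ethers. The neutral thermal conditions spare the flavone.

Step 9
Reactants: 15 benzyl γ-pyranone
Product: 16 2-{3-[(6-[4-(benzyloxy)phenyl]-4-[(tert-butyldimethylsilyl)oxy]-2H-pyran-2-ylidene)methyl]-4-methoxyphenyl}-5,7-dimethoxy-6-methyl-4H-chromen-4-one (E/Z mixture, geometry without consequence)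
Conditions: TBSOTf (1.1 equiv), Et3N (1.5 equiv), CH2Cl2, 0 °C; pentane, filtration under argon, evaporation; used at once
Reagents that add atoms: tert-butyldimethylsilyl triflate CC(C)(C)[Si](C)(C)OS(=O)(=O)C(F)(F)F
Why: O-silylation of the pyranone carbonyl gives a 4-silyloxypyrylium ion whose benzylic C8''–H is acidic enough for Et3N (soft enolisation, the classical anhydrobase formation from a 2-alkylpyrylium salt). The flavone carbonyl of unit 1 can be silylated only reversibly because it has no acidic vinylogous C–H, so the equilibrium should drain towards 16.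

Step 10
Reactants: 16 silyl trienol ether; 17 malonyl dichloride
Product: 20 2-[4-(benzyloxy)phenyl]-8-[5-(5,7-dimethoxy-6-methyl-4-oxo-4H-chromen-2-yl)-2-methoxyphenyl]-5,7-dihydroxy-4H-chromen-4-one, via keto acyl chloride 18 (not isolated), via dienylketene 19 (not isolated)
Conditions: slow addition of 16 to 17 (1.2 equiv) and 2,6-di-tert-butyl-4-methylpyridine (1.2 equiv), CH2Cl2 (0.01 M), −78 °C to rt, then 40 °C; NaHCO3, MeOH/H2O work-up
Reagents that add atoms: none
Why: Proposed new method: the exocyclic carbon C8'' of 16 is the terminus of a silyl trienol ether, and its acylation by one acid chloride group of 17 restores an aromatic 4-silyloxypyrylium ion, from which chloride takes the silyl group to leave the keto acyl chloride 18. The C8''–H of 18 is benzylic, α to the new ketone and vinylogously α to C4''=O, so 18 should enolise and give up HCl to the hindered pyridine to form the dienylketene 19, C4a''=C8a''–C8''=C7''(OH)–C6''H=C5''=O. Ring D is then closed by a six-electron electrocyclisation of 19 (equally describable as a 6-exo-trig C-acylation of the enol ether β-carbon C4a''), which forms C4a''–C5'', and tautomerisation gives the 5'',7''-dihydroxychromenone. The closest known reaction types are the Effenberger annulation (malonyl dichloride acylates the α and α' carbons of a silyl or alkyl enol ether to a cyclic 1,3,5-tricarbonyl compound), the acylation of 2-alkylidenepyrans at the exocyclic carbon, and the dienylketene electrocyclisation that ends the Danheiser benzannulation, but none of them has been shown with a γ-pyranone as the masked ketone. The placement of the aryl group at C8'' and not C6'' needs no selectivity, because O1''–C8a'' and C8''–C3' exist before the ring is made, and because 17 is symmetric a first attack at C4a'' instead of C8'' leads to the same product. O-cyclisation to a 4-hydroxy-2-pyranone, the usual competitor of this annulation, is shut off because the enol oxygen is tied up as O1'' and the oxygen of C4''=O cannot reach C5''. Closure of 19 onto C2' of ring B would have to break benzene aromaticity at a carbon meta to the methoxy group and ortho to the electron-poor chromenone, whereas the C4a''=C8a'' bond of a γ-pyranone is only weakly aromatic and polarised towards C4a''; inverse addition and high dilution should hold back the 2:1 adduct and ketene dimers. No stereocentre is formed, and the new C3'–C8'' axis arises as a racemate.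

Step 11
Reactants: 20 protected biflavone
Product: 21 taiwanhomoflavone A, 8-[5-(5-hydroxy-7-methoxy-6-methyl-4-oxo-4H-chromen-2-yl)-2-methoxyphenyl]-5,7-dihydroxy-2-(4-hydroxyphenyl)-4H-chromen-4-one
Conditions: BCl3 (8 equiv), pentamethylbenzene (3 equiv), CH2Cl2, −78 to 0 °C; MeOH, then 1 M HCl
Reagents that add atoms: none
Why: BCl3 binds to C4=O and cleaves the peri 5-O-methyl ether through a six-membered chelate, a known selective demethylation of 5-methoxyflavones. With pentamethylbenzene as cation scavenger it also cleaves the aryl benzyl ether at low temperature. The non-chelated methyl ethers at C7 and C4' should be inert to BCl3 at these temperatures.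

## Compound list

1 | 2,6-dimethoxytoluene | COc1cccc(OC)c1C | starting material
2 | 2-(3,5-dimethoxy-4-methylphenyl)-4,4,5,5-tetramethyl-1,3,2-dioxaborolane (not isolated) | COc1cc(B2OC(C)(C)C(C)(C)O2)cc(OC)c1C | intermediate
3 | 3,5-dimethoxy-4-methylphenol | COc1cc(O)cc(OC)c1C | intermediate
4 | 1-(6-hydroxy-2,4-dimethoxy-3-methylphenyl)ethan-1-one | CC(=O)c1c(O)cc(OC)c(C)c1OC | intermediate
5 | methyl 2-(2-methoxyphenyl)acetate | COC(=O)Cc1ccccc1OC | starting material
6 | methyl 2-(5-formyl-2-methoxyphenyl)acetate | COC(=O)Cc1cc(C=O)ccc1OC | intermediate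
7 | 2-{5-[(1E)-3-(6-hydroxy-2,4-dimethoxy-3-methylphenyl)-3-oxoprop-1-en-1-yl]-2-methoxyphenyl}acetic acid | COc1ccc(/C=C/C(=O)c2c(O)cc(OC)c(C)c2OC)cc1CC(=O)O | intermediate
8 | 2-[5-(5,7-dimethoxy-6-methyl-4-oxo-4H-chromen-2-yl)-2-methoxyphenyl]acetic acid | COc1ccc(-c2cc(=O)c3c(OC)c(C)c(OC)cc3o2)cc1CC(=O)O | intermediate
9 | Meldrum's acid (2,2-dimethyl-1,3-dioxane-4,6-dione) | CC1(C)OC(=O)CC(=O)O1 | starting material
10 | 5-{2-[5-(5,7-dimethoxy-6-methyl-4-oxo-4H-chromen-2-yl)-2-methoxyphenyl]-1-hydroxyethylidene}-2,2-dimethyl-1,3-dioxane-4,6-dione | COc1ccc(-c2cc(=O)c3c(OC)c(C)c(OC)cc3o2)cc1CC(O)=C1C(=O)OC(C)(C)OC1=O | intermediate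
11 | 1-(benzyloxy)-4-iodobenzene | Ic1ccc(OCc2ccccc2)cc1 | starting material
12 | 1-(benzyloxy)-4-(1-ethoxyethenyl)benzene | C=C(OCC)c1ccc(OCc2ccccc2)cc1 | intermediate
13 | 4-[5-(5,7-dimethoxy-6-methyl-4-oxo-4H-chromen-2-yl)-2-methoxyphenyl]-3-oxobut-1-en-1-one (acylketene, not isolated) | COc1ccc(-c2cc(=O)c3c(OC)c(C)c(OC)cc3o2)cc1CC(=O)C=C=O | intermediate
14 | 2-[4-(benzyloxy)phenyl]-2-ethoxy-6-{[5-(5,7-dimethoxy-6-methyl-4-oxo-4H-chromen-2-yl)-2-methoxyphenyl]methyl}-2,3-dihydro-4H-pyran-4-one (racemic, not isolated) | COc1ccc(-c2cc(=O)c3c(OC)c(C)c(OC)cc3o2)cc1CC1=CC(=O)CC(OCC)(c2ccc(OCc3ccccc3)cc2)O1 | intermediate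
15 | 2-(3-{[6-(4-(benzyloxy)phenyl)-4-oxo-4H-pyran-2-yl]methyl}-4-methoxyphenyl)-5,7-dimethoxy-6-methyl-4H-chromen-4-one | COc1ccc(-c2cc(=O)c3c(OC)c(C)c(OC)cc3o2)cc1Cc1cc(=O)cc(-c2ccc(OCc3ccccc3)cc2)o1 | intermediate
16 | 2-{3-[(6-[4-(benzyloxy)phenyl]-4-[(tert-butyldimethylsilyl)oxy]-2H-pyran-2-ylidene)methyl]-4-methoxyphenyl}-5,7-dimethoxy-6-methyl-4H-chromen-4-one (E/Z mixture) | COc1ccc(-c2cc(=O)c3c(OC)c(C)c(OC)cc3o2)cc1C=C1C=C(O[Si](C)(C)C(C)(C)C)C=C(c2ccc(OCc3ccccc3)cc2)O1 | intermediate
17 | malonyl dichloride | O=C(Cl)CC(=O)Cl | starting material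
18 | 4-{6-[4-(benzyloxy)phenyl]-4-oxo-4H-pyran-2-yl}-4-[5-(5,7-dimethoxy-6-methyl-4-oxo-4H-chromen-2-yl)-2-methoxyphenyl]-3-oxobutanoyl chloride (racemic, not isolated) | COc1ccc(-c2cc(=O)c3c(OC)c(C)c(OC)cc3o2)cc1C(C(=O)CC(=O)Cl)c1cc(=O)cc(-c2ccc(OCc3ccccc3)cc2)o1 | intermediate
19 | 4-{6-[4-(benzyloxy)phenyl]-4-oxo-4H-pyran-2-yl}-4-[5-(5,7-dimethoxy-6-methyl-4-oxo-4H-chromen-2-yl)-2-methoxyphenyl]-3-hydroxybuta-1,3-dien-1-one (dienylketene, not isolated) | COc1ccc(-c2cc(=O)c3c(OC)c(C)c(OC)cc3o2)cc1C(=C(O)C=C=O)c1cc(=O)cc(-c2ccc(OCc3ccccc3)cc2)o1 | intermediate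
20 | 2-[4-(benzyloxy)phenyl]-8-[5-(5,7-dimethoxy-6-methyl-4-oxo-4H-chromen-2-yl)-2-methoxyphenyl]-5,7-dihydroxy-4H-chromen-4-one | COc1ccc(-c2cc(=O)c3c(OC)c(C)c(OC)cc3o2)cc1-c1c(O)cc(O)c2c(=O)cc(-c3ccc(OCc4ccccc4)cc3)oc12 | intermediate
21 | taiwanhomoflavone A | COc1ccc(-c2cc(=O)c3c(O)c(C)c(OC)cc3o2)cc1-c1c(O)cc(O)c2c(=O)cc(-c3ccc(O)cc3)oc12 | target

## Step count and least certain steps

Total step count: 11. Longest linear sequence: 9 (steps 1, 2, 4, 5, 6, 8, 9, 10, 11).

**Step 10 (key step, bears the label "Proposed new method:").**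
- *What may go wrong:*
  - Proton transfer from the acidic CH2 of 17, or from liberated HCl, to the basic exocyclic carbon of 16 would simply return 15.
  - A second molecule of 16 may be acylated intermolecularly by 18.
  - The ketene may oligomerise if closure at the weakly nucleophilic pyranone carbon is slow.
  - Closure onto ring B is the least likely diversion.
- *Fallback (known chemistry only; sets out from 4 and comes back at 21):*
  - Claisen–Schmidt condensation of 4 with commercial 3-bromo-4-methoxybenzaldehyde (KOH, EtOH) would give (2E)-3-(3-bromo-4-methoxyphenyl)-1-(6-hydroxy-2,4-dimethoxy-3-methylphenyl)prop-2-en-1-one F1.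
  - I2 in DMSO would give 2-(3-bromo-4-methoxyphenyl)-5,7-dimethoxy-6-methyl-4H-chromen-4-one F2.
  - Miyaura borylation (B2pin2, PdCl2(dppf), KOAc, dioxane, 90 °C) would give 5,7-dimethoxy-2-[4-methoxy-3-(4,4,5,5-tetramethyl-1,3,2-dioxaborolan-2-yl)phenyl]-6-methyl-4H-chromen-4-one F3.
  - In parallel, commercial apigenin would be perbenzylated (BnBr, K2CO3, DMF, 80 °C) to 5,7-bis(benzyloxy)-2-[4-(benzyloxy)phenyl]-4H-chromen-4-one F4.
  - F4 would be iodinated (I2, CF3CO2Ag, CH2Cl2) to 5,7-bis(benzyloxy)-2-[4-(benzyloxy)phenyl]-8-iodo-4H-chromen-4-one F5.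
  - Suzuki–Miyaura coupling of F3 with F5 (Pd(PPh3)4, K3PO4, dioxane/H2O, 90 °C) would give 5,7-bis(benzyloxy)-2-[4-(benzyloxy)phenyl]-8-[5-(5,7-dimethoxy-6-methyl-4-oxo-4H-chromen-2-yl)-2-methoxyphenyl]-4H-chromen-4-one F6.
  - The conditions of step 11 would convert F6 into 21.

**Step 9.**
- *What may go wrong:* the very electron-rich trienol ether may hydrolyse or oxidise in air during its non-aqueous isolation. Conversion may be incomplete because the silyl triflate is shared with the basic flavone carbonyl of unit 1.
- *Fallback (sets out from 15 and comes back at 20; no preformed nucleophile):*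
  - 15 itself would be heated with bis(2,4,6-trichlorophenyl) malonate in bromobenzene or diphenyl ether (150–200 °C).
  - This active ester releases an (aryloxycarbonyl)ketene, which should C-acylate the small equilibrium share of the 4-hydroxy-2-benzylidenepyran tautomer of 15.
  - Loss of the second aryloxide leads to 19 and on to 20.

**Step 8.**
- *What may go wrong:* ethanol may be lost early from 14, and the alcohol would then trap 13. The strongly acidic enol 10 may protonate and oligomerise the donor-substituted enol ether 12. The acylketene 13 may dimerise.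
- *Fallback (sets out from 8 and comes back at 15; anionic chain assembly in place of the cycloaddition):*
  - Claisen condensation of 4'-benzyloxyacetophenone with ethyl acetate (NaH, THF) would give 1-[4-(benzyloxy)phenyl]butane-1,3-dione F7.
  - Fischer esterification of 8 would give methyl 2-[5-(5,7-dimethoxy-6-methyl-4-oxo-4H-chromen-2-yl)-2-methoxyphenyl]acetate F8.
  - The 1,3-dianion of F7 (LDA, THF, −78 °C, with extra base for the benzylic CH2 of the ester) would be acylated at its terminal carbon by F8. The product would be 1-[4-(benzyloxy)phenyl]-6-[5-(5,7-dimethoxy-6-methyl-4-oxo-4H-chromen-2-yl)-2-methoxyphenyl]hexane-1,3,5-trione F9.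
  - Trifluoroacetic acid would cyclodehydrate F9 to 15.

**Step 11.**
- *What may go wrong:*
  - Cleavage of the hindered 5-O-methyl ether may be incomplete.
  - Over-cleavage may occur at 7-OCH3, which is twisted out of plane by the 6-methyl group.
  - The electron-rich ring D may be C-benzylated if it outcompetes the scavenger for the benzyl cation.
- *Fallback (sets out from 20 and comes back at 21; two orthogonal cleavages without a free benzyl cation):*
  - Hydrogenolysis (H2, Pd/C, THF/MeOH) would give 8-[5-(5,7-dimethoxy-6-methyl-4-oxo-4H-chromen-2-yl)-2-methoxyphenyl]-5,7-dihydroxy-2-(4-hydroxyphenyl)-4H-chromen-4-one F10.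
  - Chelation-controlled demethylation with AlCl3 in MeCN at reflux would then give 21.

**Step 5.**
- *What may go wrong:* the benzylic CH2 of the free arylacetic acid may be oxidised (α-iodination followed by Kornblum oxidation or decarboxylation). Ring A may be iodinated at C8.
- *Fallback (sets out from 7 and comes back at 8; redox-neutral ring closure first, then dehydrogenation by hydride abstraction):*
  - NaOAc in refluxing EtOH would give 2-[5-(5,7-dimethoxy-6-methyl-4-oxochroman-2-yl)-2-methoxyphenyl]acetic acid F11 (racemic).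
  - DDQ in refluxing dioxane would oxidise F11 to 8.

## Further compounds

F1 | step 10 | (2E)-3-(3-bromo-4-methoxyphenyl)-1-(6-hydroxy-2,4-dimethoxy-3-methylphenyl)prop-2-en-1-one | COc1ccc(/C=C/C(=O)c2c(O)cc(OC)c(C)c2OC)cc1Br
F2 | step 10 | 2-(3-bromo-4-methoxyphenyl)-5,7-dimethoxy-6-methyl-4H-chromen-4-one | COc1ccc(-c2cc(=O)c3c(OC)c(C)c(OC)cc3o2)cc1Br
F3 | step 10 | 5,7-dimethoxy-2-[4-methoxy-3-(4,4,5,5-tetramethyl-1,3,2-dioxaborolan-2-yl)phenyl]-6-methyl-4H-chromen-4-one | COc1ccc(-c2cc(=O)c3c(OC)c(C)c(OC)cc3o2)cc1B1OC(C)(C)C(C)(C)O1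
F4 | step 10 | 5,7-bis(benzyloxy)-2-[4-(benzyloxy)phenyl]-4H-chromen-4-one | O=c1cc(-c2ccc(OCc3ccccc3)cc2)oc2cc(OCc3ccccc3)cc(OCc3ccccc3)c12
F5 | step 10 | 5,7-bis(benzyloxy)-2-[4-(benzyloxy)phenyl]-8-iodo-4H-chromen-4-one | O=c1cc(-c2ccc(OCc3ccccc3)cc2)oc2c(I)c(OCc3ccccc3)cc(OCc3ccccc3)c12
F6 | step 10 | 5,7-bis(benzyloxy)-2-[4-(benzyloxy)phenyl]-8-[5-(5,7-dimethoxy-6-methyl-4-oxo-4H-chromen-2-yl)-2-methoxyphenyl]-4H-chromen-4-one | COc1ccc(-c2cc(=O)c3c(OC)c(C)c(OC)cc3o2)cc1-c1c(OCc2ccccc2)cc(OCc2ccccc2)c2c(=O)cc(-c3ccc(OCc4ccccc4)cc3)oc12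
F0 | step 9 | none | none
F7 | step 8 | 1-[4-(benzyloxy)phenyl]butane-1,3-dione | CC(=O)CC(=O)c1ccc(OCc2ccccc2)cc1
F8 | step 8 | methyl 2-[5-(5,7-dimethoxy-6-methyl-4-oxo-4H-chromen-2-yl)-2-methoxyphenyl]acetate | COC(=O)Cc1cc(-c2cc(=O)c3c(OC)c(C)c(OC)cc3o2)ccc1OC
F9 | step 8 | 1-[4-(benzyloxy)phenyl]-6-[5-(5,7-dimethoxy-6-methyl-4-oxo-4H-chromen-2-yl)-2-methoxyphenyl]hexane-1,3,5-trione | COc1ccc(-c2cc(=O)c3c(OC)c(C)c(OC)cc3o2)cc1CC(=O)CC(=O)CC(=O)c1ccc(OCc2ccccc2)cc1
F10 | step 11 | 8-[5-(5,7-dimethoxy-6-methyl-4-oxo-4H-chromen-2-yl)-2-methoxyphenyl]-5,7-dihydroxy-2-(4-hydroxyphenyl)-4H-chromen-4-one | COc1ccc(-c2cc(=O)c3c(OC)c(C)c(OC)cc3o2)cc1-c1c(O)cc(O)c2c(=O)cc(-c3ccc(O)cc3)oc12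
F11 | step 5 | 2-[5-(5,7-dimethoxy-6-methyl-4-oxochroman-2-yl)-2-methoxyphenyl]acetic acid (racemic) | COc1ccc(C2CC(=O)c3c(OC)c(C)c(OC)cc3O2)cc1CC(=O)O
A1 | alternative 1 | 5,7-dimethoxy-2-[4-methoxy-3-(4,4,5,5-tetramethyl-1,3,2-dioxaborolan-2-yl)phenyl]-6-methyl-4H-chromen-4-one | COc1ccc(-c2cc(=O)c3c(OC)c(C)c(OC)cc3o2)cc1B1OC(C)(C)C(C)(C)O1
A2 | alternative 1 | 5,7-bis(benzyloxy)-2-[4-(benzyloxy)phenyl]-8-iodo-4H-chromen-4-one | O=c1cc(-c2ccc(OCc3ccccc3)cc2)oc2c(I)c(OCc3ccccc3)cc(OCc3ccccc3)c12
A3 | alternative 2 | 5-hydroxy-2-(4-hydroxyphenyl)-7-methoxy-6-methyl-4H-chromen-4-one | COc1cc2oc(-c3ccc(O)cc3)cc(=O)c2c(O)c1C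
A4 | alternative 2 | apigenin, 5,7-dihydroxy-2-(4-hydroxyphenyl)-4H-chromen-4-one | O=c1cc(-c2ccc(O)cc2)oc2cc(O)cc(O)c12
A5 | alternative 2 | 5,7-dihydroxy-8-[2-hydroxy-5-(5-hydroxy-7-methoxy-6-methyl-4-oxo-4H-chromen-2-yl)phenyl]-2-(4-hydroxyphenyl)-4H-chromen-4-one | COc1cc2oc(-c3ccc(O)c(-c4c(O)cc(O)c5c(=O)cc(-c6ccc(O)cc6)oc45)c3)cc(=O)c2c(O)c1C
A6 | alternative 3 | methyl 6-[5-(5,7-dimethoxy-6-methyl-4-oxo-4H-chromen-2-yl)-2-methoxyphenyl]-3,5-dioxohexanoate | COC(=O)CC(=O)CC(=O)Cc1cc(-c2cc(=O)c3c(OC)c(C)c(OC)cc3o2)ccc1OC
A7 | alternative 3 | 5,7-dimethoxy-2-[4-methoxy-3-(2,4,6-trihydroxyphenyl)phenyl]-6-methyl-4H-chromen-4-one | COc1ccc(-c2cc(=O)c3c(OC)c(C)c(OC)cc3o2)cc1-c1c(O)cc(O)cc1O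
A8 | alternative 3 | 6-[5-(5,7-dimethoxy-6-methyl-4-oxo-4H-chromen-2-yl)-2-methoxyphenyl]-5,7-dihydroxy-2-(4-hydroxyphenyl)-4H-chromen-4-one | COc1ccc(-c2cc(=O)c3c(OC)c(C)c(OC)cc3o2)cc1-c1c(O)cc2oc(-c3ccc(O)cc3)cc(=O)c2c1O
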